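**Retrosynthetic overview**

- The target is cut at the C8–C9 bond of the nonadienyl chain (B-alkyl Suzuki coupling) into a C11 vinylcyclohexanol and a C14 alkenyl iodide that already carries the butenolide carbons as an alkylated dioxanone hydrazone. The butenolide is closed last, from an α-hydroxy ketone and Ph3P=C=C=O.
- The cyclohexane is numbered as in the 2-hydroxy-2,6,6-trimethylcyclohexyl group (C1 side chain, C2 carbinol, C6 gem-dimethyl). It is made in one operation from 4-methylpent-4-enal and a chiral 3-methyl-4-oxopent-2-enoate by an iron-hydride radical–polar crossover annulation that forms C1–C6 (radical conjugate addition) and C2–C3 (aldol).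
- The enabling feature is the quaternary gem-dimethyl C6 next to the chain-bearing C1 (a tertiary radical from an isopropenyl group adding to an enoate carbon), together with the methyl-bearing carbinol C2, which is the Baeyer–Villiger image of the α-carbon of a methyl ketone enolate closing on a C3 aldehyde. The extra C3 hydroxyl and the acetyl oxidation level are removed in steps 5–7.
- Stereocontrol: C1 comes from an 8-phenylmenthyl ester and C2 is relayed from C1 by A(1,3) strain in the same event. Butenolide C5 comes from a RAMP-hydrazone alkylation, the Z-alkene from syn-carbocupration of an ynoate, and the E-alkene from hydrozirconation/iodination.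
- Ring order: cyclohexane (step 4), then a temporary dioxanone (made in step 11, opened in step 21), then the butenolide (step 23).

Key step: step 4

Remark on names: "(1S,2R,5S)-8-phenylmenthyl" stands for (1S,2R,5S)-5-methyl-2-(2-phenylpropan-2-yl)cyclohexyl; TBDPS = tert-butyldiphenylsilyl; TBS = tert-butyldimethylsilyl.

Assumption: the 8-phenylmenthyl enoate of step 4 reacts from its s-cis (C=O/C=C) conformer with the ester carbonyl syn to the carbinol C–H, so the phenyl group covers the enoate face on the side of the auxiliary's C2; on this model the (1S,2R,5S) alcohol gives the (S) configuration at ring C1, and if the sense proved opposite the enantiomeric alcohol would be used in step 2 with nothing else changed.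

**Route**

Step 1
Reactants: 1 4-methylpent-4-en-1-ol
Product: 2 4-methylpent-4-enal
Conditions: TEMPO (cat.), PhI(OAc)2, CH2Cl2, rt
Reagents that add atoms: none
Why: The oxoammonium (TEMPO/PhI(OAc)2) oxidation of the primary alcohol stops at the aldehyde and does not touch the 1,1-disubstituted alkene.

Step 2
Reactants: 3 (1S,2R,5S)-5-methyl-2-(2-phenylpropan-2-yl)cyclohexan-1-ol ((+)-8-phenylmenthol); 4 2-(diethoxyphosphoryl)acetic acid
Product: 5 (1S,2R,5S)-8-phenylmenthyl 2-(diethoxyphosphoryl)acetate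
Conditions: DCC, DMAP (cat.), CH2Cl2, 0 °C to rt
Reagents that add atoms: none
Why: Steglich esterification joins the hindered secondary alcohol to the acid under neutral conditions and installs a controller that is later cleaved without an extra step.

Step 3
Reactants: 5 phosphonoacetate; 6 butane-2,3-dione
Product: 7 (1S,2R,5S)-8-phenylmenthyl (2E)-3-methyl-4-oxopent-2-enoate
Conditions: NaH, THF, 0 °C; then added to 6 (excess), −78 °C to rt
Reagents that add atoms: none
Why: Horner–Wadsworth–Emmons olefination of one carbonyl of the symmetrical diketone should give mainly the (E)-enoate with ester and acetyl trans, the minor (Z) isomer being removed by chromatography.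

Step 4
Reactants: 2 4-methylpent-4-enal; 7 keto enoate
Product: 9 (1S,2R,5S)-8-phenylmenthyl (1S,2R,3S)-2-acetyl-3-hydroxy-2,6,6-trimethylcyclohexane-1-carboxylate, via iron enolate 8 (not isolated)
Conditions: Fe(acac)3 (0.3 equiv), PhSiH3, EtOH/ethylene glycol, 0 °C to rt, 2 in excess
Reagents that add atoms: none
Why: An iron hydride formed from Fe(acac)3 and PhSiH3 transfers a hydrogen atom to the terminal carbon of the electron-rich 1,1-disubstituted alkene of 2, the tertiary radical adds to the unsubstituted alkene carbon of 7 (C1–C6 bond), the resulting tertiary α-keto radical is reduced by divalent iron to enolate 8, and 8 closes on the tethered aldehyde (C2–C3 bond) in a 6-(enolexo)-exo-trig aldol addition. The closest known reaction type is the iron-catalysed hydrogen-atom-transfer Giese addition/aldol (radical–polar crossover) annulation of γ,δ-unsaturated aldehydes with α,β-unsaturated carbonyl compounds. C1 is set by the auxiliary, whose phenyl group lies over one face of the s-cis enoate so that the bulky radical enters anti to it. C2 is relayed from C1 in the same event by A(1,3) strain: in 8 the C1–H bond eclipses the fully substituted enolate double bond, ester and aldehyde-bearing tether sit on opposite faces, and the aldehyde can only reach the face that puts acetyl trans to the ester (both equatorial, methyl axial) in the chair transition state. The C3 carbinol centre is expected cis to acetyl from a metal-bridged transition state but is of no consequence because it is removed in steps 5 and 6. The step needs hydrogen-atom transfer to 2 and not to 7, radical addition at the CH terminus of 7, and ring closure faster than protonation of the enolate, which the electronic contrast of the two alkenes, the 3-methyl group of 7 and the six-membered chair closure should secure in that order.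

Step 5
Reactants: 9 hydroxy keto ester
Product: 10 (1S,2R,5S)-8-phenylmenthyl (1S,2R,3S)-2-acetyl-2,6,6-trimethyl-3-[(phenoxycarbonothioyl)oxy]cyclohexane-1-carboxylate
Conditions: PhOC(S)Cl, pyridine, DMAP (cat.), MeCN, rt
Reagents that add atoms: O-phenyl chlorothionoformate, S=C(Cl)Oc1ccccc1
Why: Thioacylation of the secondary alcohol (first stage of a Barton–McCombie deoxygenation) under weakly basic conditions should leave the retro-aldol-prone β-hydroxy ketone intact.

Step 6
Reactants: 10 thionocarbonate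
Product: 11 (1S,2R,5S)-8-phenylmenthyl (1S,2S)-2-acetyl-2,6,6-trimethylcyclohexane-1-carboxylate
Conditions: Bu3SnH (0.5 M), AIBN (cat.), (PhSe)2 (cat.), benzene, 80 °C
Reagents that add atoms: none
Why: Barton–McCombie radical deoxygenation removes the auxiliary C3 oxygen from either carbinol epimer, and PhSeH generated from (PhSe)2 should trap the C3 radical fast enough to outrun a 1,2-acyl shift, while C1 and C2 are not touched.

Step 7
Reactants: 11 keto ester
Product: 12 (1S,2R,5S)-8-phenylmenthyl (1S,2S)-2-(acetyloxy)-2,6,6-trimethylcyclohexane-1-carboxylate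
Conditions: mCPBA, NaHCO3, CH2Cl2, rt
Reagents that add atoms: mCPBA (3-chloroperoxybenzoic acid), OOC(=O)c1cccc(Cl)c1
Why: In the Baeyer–Villiger oxidation the tertiary C2 migrates in preference to methyl and with retention, which turns the acetyl group into the C2 oxygen with the configuration fixed in step 4.

Step 8
Reactants: 12 acetoxy ester
Product: 13 (1S,2R)-2-(hydroxymethyl)-1,3,3-trimethylcyclohexan-1-ol
Conditions: LiAlH4, THF, 0 °C to reflux
Reagents that add atoms: none
Why: LiAlH4 reduces the hindered ester to the primary alcohol and cleaves the acetate in the same operation (ester reduction), releasing the auxiliary alcohol 3 for recovery.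

Step 9
Reactants: 13 diol
Product: 14 (1S,2S)-2-hydroxy-2,6,6-trimethylcyclohexane-1-carbaldehyde
Conditions: Dess–Martin periodinane, NaHCO3, CH2Cl2, 0 °C to rt
Reagents that add atoms: none
Why: Dess–Martin oxidation converts only the primary alcohol, the tertiary one being inert, and the buffered neutral medium should avoid retro-aldol opening of the β-hydroxy aldehyde.

Step 10
Reactants: 14 hydroxy aldehyde
Product: 15 (1S,2S)-2-ethenyl-1,3,3-trimethylcyclohexan-1-ol
Conditions: Zn, CH2Br2, TiCl4, THF/CH2Cl2, 0 °C to rt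
Reagents that add atoms: dibromomethane, BrCBr
Why: Takai–Lombardo methylenation is non-basic and tolerates hindered carbonyls and free hydroxyl groups, so the aldehyde should become the vinyl group without retro-aldol cleavage or epimerisation at C1.

Step 11
Reactants: 16 (2R)-2-(methoxymethyl)pyrrolidin-1-amine (RAMP); 17 2,2-dimethyl-1,3-dioxan-5-one
Product: 18 (2R)-N-(2,2-dimethyl-1,3-dioxan-5-ylidene)-2-(methoxymethyl)pyrrolidin-1-amine
Conditions: benzene, reflux, Dean–Stark trap
Reagents that add atoms: none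
Why: Condensation of the ketone with the hydrazine (hydrazone formation with azeotropic removal of water) gives the chiral azaenolate precursor.

Step 12
Reactants: 19 methyl 4-hydroxybut-2-ynoate
Product: 20 methyl 4-[(tert-butyldiphenylsilyl)oxy]but-2-ynoate
Conditions: TBDPSCl, imidazole, CH2Cl2, 0 °C
Reagents that add atoms: tert-butyl(chloro)diphenylsilane, CC(C)(C)[Si](Cl)(c1ccccc1)c1ccccc1
Why: Silyl ether formation at the primary alcohol gives an acid-stable protecting group that should survive steps 20 and 21.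

Step 13
Reactants: 21 pent-3-yn-1-ol
Product: 22 5-bromopent-2-yne
Conditions: CBr4, PPh3, CH2Cl2, 0 °C
Reagents that add atoms: tetrabromomethane, BrC(Br)(Br)Br
Why: Appel bromination converts the primary homopropargylic alcohol into the bromide needed for the Grignard reagent.

Step 14
Reactants: 22 5-bromopent-2-yne; 20 silyloxy ynoate
Product: 25 methyl (2Z)-3-{[(tert-butyldiphenylsilyl)oxy]methyl}oct-2-en-6-ynoate, via pent-3-yn-1-ylmagnesium bromide 23 (not isolated), via pent-3-yn-1-ylcopper 24 (not isolated)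
Conditions: Mg, THF, rt; CuBr·SMe2, −40 °C; 20, −78 °C; aq. NH4Cl at −78 °C
Reagents that add atoms: none
Why: syn-Carbocupration of the ynoate (conjugate addition of the organocopper reagent) followed by protonation at −78 °C places the new chain trans to the ester, which fixes the (Z) geometry of the trisubstituted alkene.

Step 15
Reactants: 25 enoate
Product: 26 (2Z)-3-{[(tert-butyldiphenylsilyl)oxy]methyl}oct-2-en-6-yn-1-ol
Conditions: DIBAL-H, CH2Cl2, −78 °C to 0 °C
Reagents that add atoms: none
Why: DIBAL-H 1,2-reduction of the enoate gives the allylic alcohol without touching the alkyne or the alkene geometry.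

Step 16
Reactants: 26 enynol
Product: 28 (2Z,6E)-3-{[(tert-butyldiphenylsilyl)oxy]methyl}-7-iodoocta-2,6-dien-1-ol, via alkenylzirconocene chloride 27 (not isolated)
Conditions: Cp2Zr(H)Cl (3 equiv), THF, rt to 40 °C; then I2, 0 °C
Reagents that add atoms: iodine, [I][I]
Why: Hydrozirconation adds Zr–H syn across the alkyne with zirconium at the less hindered methyl-bearing carbon (equilibrated by excess reagent, one equivalent being consumed by the hydroxyl group), and iodinolysis with retention gives the (E)-2-iodoalkene.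

Step 17
Reactants: 28 iodo dienol
Product: 29 (2Z,6E)-1-bromo-3-{[(tert-butyldiphenylsilyl)oxy]methyl}-7-iodoocta-2,6-diene
Conditions: CBr4, PPh3, CH2Cl2, 0 °C
Reagents that add atoms: tetrabromomethane, BrC(Br)(Br)Br
Why: Appel bromination of the primary allylic alcohol should proceed without allylic transposition at 0 °C and leaves the alkenyl iodide untouched.

Step 18
Reactants: 18 RAMP hydrazone; 29 allylic bromide
Product: 31 (2R)-N-[(4R)-4-[(2Z,6E)-3-{[(tert-butyldiphenylsilyl)oxy]methyl}-7-iodoocta-2,6-dien-1-yl]-2,2-dimethyl-1,3-dioxan-5-ylidene]-2-(methoxymethyl)pyrrolidin-1-amine, via lithium azaenolate 30 (not isolated)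
Conditions: 18 (slight excess), t-BuLi, THF, −78 °C; then 29, −100 °C to rt
Reagents that add atoms: none
Why: In the Enders hydrazone alkylation the chelated lithium azaenolate of the (R)-auxiliary is attacked by the allylic bromide on the face that gives the (4R)-dioxanone derivative, the future C5 of the butenolide, and the alkenyl iodide is inert to the azaenolate.

Step 19
Reactants: 15 vinylcyclohexanol; 31 iodo hydrazone
Product: 33 (2R)-N-[(4R)-4-[(2Z,6E)-3-{[(tert-butyldiphenylsilyl)oxy]methyl}-9-[(1S,2S)-2-hydroxy-2,6,6-trimethylcyclohexyl]-7-methylnona-2,6-dien-1-yl]-2,2-dimethyl-1,3-dioxan-5-ylidene]-2-(methoxymethyl)pyrrolidin-1-amine, via B-alkyl-9-BBN 32 (not isolated)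
Conditions: 15, 9-BBN, THF, rt; then 31, Pd(dppf)Cl2 (cat.), AsPh3 (cat.), Cs2CO3, DMF/H2O, rt
Reagents that add atoms: none
Why: Anti-Markovnikov hydroboration of the vinyl group followed by B-alkyl Suzuki–Miyaura coupling with the alkenyl iodide forms the sp3–sp2 bond with retention of the (E) geometry, while the hydrazone shields the α-stereocentre from the base.

Step 20
Reactants: 33 coupled hydrazone
Product: 34 (4R)-4-[(2Z,6E)-3-{[(tert-butyldiphenylsilyl)oxy]methyl}-9-[(1S,2S)-2-hydroxy-2,6,6-trimethylcyclohexyl]-7-methylnona-2,6-dien-1-yl]-2,2-dimethyl-1,3-dioxan-5-one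
Conditions: sat. aq. oxalic acid, Et2O, rt
Reagents that add atoms: water, O
Why: Two-phase hydrolysis of the hydrazone with oxalic acid should liberate the ketone without epimerising the α-stereocentre and returns the auxiliary.

Step 21
Reactants: 34 dioxanone
Product: 35 (3R,5Z,9E)-6-{[(tert-butyldiphenylsilyl)oxy]methyl}-1,3-dihydroxy-12-[(1S,2S)-2-hydroxy-2,6,6-trimethylcyclohexyl]-10-methyldodeca-5,9-dien-2-one
Conditions: 1 M aq. HCl, THF, 0 °C to rt
Reagents that add atoms: none
Why: Acid-catalysed acetal hydrolysis frees the 1,3-diol while the tert-butyldiphenylsilyl ether and the tertiary alcohol should survive dilute acid.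

Step 22
Reactants: 35 dihydroxy ketone
Product: 36 (3R,5Z,9E)-1-[(tert-butyldimethylsilyl)oxy]-6-{[(tert-butyldiphenylsilyl)oxy]methyl}-3-hydroxy-12-[(1S,2S)-2-hydroxy-2,6,6-trimethylcyclohexyl]-10-methyldodeca-5,9-dien-2-one
Conditions: TBSCl (1.05 equiv), imidazole, CH2Cl2, −20 °C
Reagents that add atoms: tert-butyl(chloro)dimethylsilane, CC(C)(C)[Si](C)(C)Cl
Why: Kinetic silyl ether formation is selective for the unhindered primary hydroxyl over the secondary and tertiary ones.

Step 23
Reactants: 36 α-hydroxy ketone; 37 (triphenylphosphoranylidene)ketene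
Product: 39 (5R)-4-{[(tert-butyldimethylsilyl)oxy]methyl}-5-[(2Z,6E)-3-{[(tert-butyldiphenylsilyl)oxy]methyl}-9-[(1S,2S)-2-hydroxy-2,6,6-trimethylcyclohexyl]-7-methylnona-2,6-dien-1-yl]furan-2(5H)-one, via phosphorus ylide ester 38 (not isolated)
Conditions: toluene, 90 °C
Reagents that add atoms: none
Why: The secondary hydroxyl adds to the ketene ylide to give ester ylide 38, whose intramolecular Wittig reaction with the adjacent ketone closes the butenolide under neutral conditions that should not epimerise C5, while the hindered tertiary alcohol does not react.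

Step 24
Reactants: 39 bis-silyl butenolide
Product: 40 (5R)-4-(hydroxymethyl)-5-[(2Z,6E)-3-(hydroxymethyl)-9-[(1S,2S)-2-hydroxy-2,6,6-trimethylcyclohexyl]-7-methylnona-2,6-dien-1-yl]furan-2(5H)-one
Conditions: HF·pyridine, pyridine, THF, 0 °C to rt
Reagents that add atoms: none
Why: Fluoride-mediated desilylation with pyridine-buffered HF should remove both silyl ethers and leave the base-sensitive butenolide and the tertiary alcohol intact.

**Compound list**

1 | 4-methylpent-4-en-1-ol | CC(=C)CCCO | starting material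
2 | 4-methylpent-4-enal | CC(=C)CCC=O | intermediate
3 | (1S,2R,5S)-5-methyl-2-(2-phenylpropan-2-yl)cyclohexan-1-ol ((+)-8-phenylmenthol) | CC(C)(c1ccccc1)[C@H]1CC[C@H](C)C[C@@H]1O | starting material
4 | 2-(diethoxyphosphoryl)acetic acid | CCOP(=O)(CC(=O)O)OCC | starting material
5 | (1S,2R,5S)-8-phenylmenthyl 2-(diethoxyphosphoryl)acetate | CC(C)(c1ccccc1)[C@H]1CC[C@H](C)C[C@@H]1OC(=O)CP(=O)(OCC)OCC | intermediate
6 | butane-2,3-dione | CC(=O)C(C)=O | starting material
7 | (1S,2R,5S)-8-phenylmenthyl (2E)-3-methyl-4-oxopent-2-enoate | CC(C)(c1ccccc1)[C@H]1CC[C@H](C)C[C@@H]1OC(=O)/C=C(\C)C(C)=O | intermediate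
8 | iron enolate: (1S,2R,5S)-8-phenylmenthyl (2S)-3-methyl-2-(2-methyl-5-oxopentan-2-yl)-4-oxidopent-3-enoate (drawn as the anion, enolate geometry not fixed) | CC(C)(c1ccccc1)[C@H]1CC[C@H](C)C[C@@H]1OC(=O)[C@@H](C(C)(C)CCC=O)C(C)=C(C)[O-] | intermediate
9 | (1S,2R,5S)-8-phenylmenthyl (1S,2R,3S)-2-acetyl-3-hydroxy-2,6,6-trimethylcyclohexane-1-carboxylate | CC(C)(c1ccccc1)[C@H]1CC[C@H](C)C[C@@H]1OC(=O)[C@H]1C(C)(C)CC[C@H](O)[C@]1(C)C(C)=O | intermediate
10 | (1S,2R,5S)-8-phenylmenthyl (1S,2R,3S)-2-acetyl-2,6,6-trimethyl-3-[(phenoxycarbonothioyl)oxy]cyclohexane-1-carboxylate | CC(C)(c1ccccc1)[C@H]1CC[C@H](C)C[C@@H]1OC(=O)[C@H]1C(C)(C)CC[C@H](OC(=S)Oc2ccccc2)[C@]1(C)C(C)=O | intermediate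
11 | (1S,2R,5S)-8-phenylmenthyl (1S,2S)-2-acetyl-2,6,6-trimethylcyclohexane-1-carboxylate | CC(C)(c1ccccc1)[C@H]1CC[C@H](C)C[C@@H]1OC(=O)[C@H]1C(C)(C)CCC[C@]1(C)C(C)=O | intermediate
12 | (1S,2R,5S)-8-phenylmenthyl (1S,2S)-2-(acetyloxy)-2,6,6-trimethylcyclohexane-1-carboxylate | CC(C)(c1ccccc1)[C@H]1CC[C@H](C)C[C@@H]1OC(=O)[C@H]1C(C)(C)CCC[C@]1(C)OC(C)=O | intermediate
13 | (1S,2R)-2-(hydroxymethyl)-1,3,3-trimethylcyclohexan-1-ol | OC[C@H]1C(C)(C)CCC[C@]1(C)O | intermediate
14 | (1S,2S)-2-hydroxy-2,6,6-trimethylcyclohexane-1-carbaldehyde | O=C[C@H]1C(C)(C)CCC[C@]1(C)O | intermediate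
15 | (1S,2S)-2-ethenyl-1,3,3-trimethylcyclohexan-1-ol | C=C[C@H]1C(C)(C)CCC[C@]1(C)O | intermediate
16 | (2R)-2-(methoxymethyl)pyrrolidin-1-amine (RAMP) | COC[C@H]1CCCN1N | starting material
17 | 2,2-dimethyl-1,3-dioxan-5-one | CC1(C)OCC(=O)CO1 | starting material
18 | (2R)-N-(2,2-dimethyl-1,3-dioxan-5-ylidene)-2-(methoxymethyl)pyrrolidin-1-amine | COC[C@H]1CCCN1N=C1COC(C)(C)OC1 | intermediate
19 | methyl 4-hydroxybut-2-ynoate | COC(=O)C#CCO | starting material
20 | methyl 4-[(tert-butyldiphenylsilyl)oxy]but-2-ynoate | COC(=O)C#CCO[Si](c1ccccc1)(c1ccccc1)C(C)(C)C | intermediate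
21 | pent-3-yn-1-ol | CC#CCCO | starting material
22 | 5-bromopent-2-yne | CC#CCCBr | intermediate
23 | pent-3-yn-1-ylmagnesium bromide | CC#CCC[Mg]Br | intermediate
24 | pent-3-yn-1-ylcopper | CC#CCC[Cu] | intermediate
25 | methyl (2Z)-3-{[(tert-butyldiphenylsilyl)oxy]methyl}oct-2-en-6-ynoate | CC#CCC/C(=C/C(=O)OC)CO[Si](c1ccccc1)(c1ccccc1)C(C)(C)C | intermediate
26 | (2Z)-3-{[(tert-butyldiphenylsilyl)oxy]methyl}oct-2-en-6-yn-1-ol | CC#CCC/C(=C/CO)CO[Si](c1ccccc1)(c1ccccc1)C(C)(C)C | intermediate
27 | (E)-alkenylzirconocene chloride of 26 with zirconium at C7 and the hydroxyl as zirconocene chloride alkoxide | C/C(=C\CC/C(=C/CO[Zr](Cl)(C1C=CC=C1)C1C=CC=C1)CO[Si](c1ccccc1)(c1ccccc1)C(C)(C)C)[Zr](Cl)(C1C=CC=C1)C1C=CC=C1 | intermediate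
28 | (2Z,6E)-3-{[(tert-butyldiphenylsilyl)oxy]methyl}-7-iodoocta-2,6-dien-1-ol | C/C(I)=C\CC/C(=C/CO)CO[Si](c1ccccc1)(c1ccccc1)C(C)(C)C | intermediate
29 | (2Z,6E)-1-bromo-3-{[(tert-butyldiphenylsilyl)oxy]methyl}-7-iodoocta-2,6-diene | C/C(I)=C\CC/C(=C/CBr)CO[Si](c1ccccc1)(c1ccccc1)C(C)(C)C | intermediate
30 | lithium azaenolate of 18 | [Li+].COC[C@H]1CCCN1[N-]C1=COC(C)(C)OC1 | intermediate
31 | (2R)-N-[(4R)-4-[(2Z,6E)-3-{[(tert-butyldiphenylsilyl)oxy]methyl}-7-iodoocta-2,6-dien-1-yl]-2,2-dimethyl-1,3-dioxan-5-ylidene]-2-(methoxymethyl)pyrrolidin-1-amine (C=N geometry not fixed) | C/C(I)=C\CC/C(=C/C[C@H]1OC(C)(C)OCC1=NN1CCC[C@@H]1COC)CO[Si](c1ccccc1)(c1ccccc1)C(C)(C)C | intermediate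
32 | 9-{2-[(1S,2S)-2-hydroxy-2,6,6-trimethylcyclohexyl]ethyl}-9-borabicyclo[3.3.1]nonane | B1(CC[C@H]2C(C)(C)CCC[C@]2(C)O)C2CCCC1CCC2 | intermediate
33 | (2R)-N-[(4R)-4-[(2Z,6E)-3-{[(tert-butyldiphenylsilyl)oxy]methyl}-9-[(1S,2S)-2-hydroxy-2,6,6-trimethylcyclohexyl]-7-methylnona-2,6-dien-1-yl]-2,2-dimethyl-1,3-dioxan-5-ylidene]-2-(methoxymethyl)pyrrolidin-1-amine (C=N geometry not fixed) | C/C(=C\CC/C(=C/C[C@H]1OC(C)(C)OCC1=NN1CCC[C@@H]1COC)CO[Si](c1ccccc1)(c1ccccc1)C(C)(C)C)CC[C@H]1C(C)(C)CCC[C@]1(C)O | intermediate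
34 | (4R)-4-[(2Z,6E)-3-{[(tert-butyldiphenylsilyl)oxy]methyl}-9-[(1S,2S)-2-hydroxy-2,6,6-trimethylcyclohexyl]-7-methylnona-2,6-dien-1-yl]-2,2-dimethyl-1,3-dioxan-5-one | C/C(=C\CC/C(=C/C[C@H]1OC(C)(C)OCC1=O)CO[Si](c1ccccc1)(c1ccccc1)C(C)(C)C)CC[C@H]1C(C)(C)CCC[C@]1(C)O | intermediate
35 | (3R,5Z,9E)-6-{[(tert-butyldiphenylsilyl)oxy]methyl}-1,3-dihydroxy-12-[(1S,2S)-2-hydroxy-2,6,6-trimethylcyclohexyl]-10-methyldodeca-5,9-dien-2-one | C/C(=C\CC/C(=C/C[C@@H](O)C(=O)CO)CO[Si](c1ccccc1)(c1ccccc1)C(C)(C)C)CC[C@H]1C(C)(C)CCC[C@]1(C)O | intermediate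
36 | (3R,5Z,9E)-1-[(tert-butyldimethylsilyl)oxy]-6-{[(tert-butyldiphenylsilyl)oxy]methyl}-3-hydroxy-12-[(1S,2S)-2-hydroxy-2,6,6-trimethylcyclohexyl]-10-methyldodeca-5,9-dien-2-one | C/C(=C\CC/C(=C/C[C@@H](O)C(=O)CO[Si](C)(C)C(C)(C)C)CO[Si](c1ccccc1)(c1ccccc1)C(C)(C)C)CC[C@H]1C(C)(C)CCC[C@]1(C)O | intermediate
37 | (triphenylphosphoranylidene)ketene | O=C=C=P(c1ccccc1)(c1ccccc1)c1ccccc1 | starting material
38 | (triphenylphosphoranylidene)acetate ester of the C3 hydroxyl of 36 (3R) | C/C(=C\CC/C(=C/C[C@@H](OC(=O)C=P(c1ccccc1)(c1ccccc1)c1ccccc1)C(=O)CO[Si](C)(C)C(C)(C)C)CO[Si](c1ccccc1)(c1ccccc1)C(C)(C)C)CC[C@H]1C(C)(C)CCC[C@]1(C)O | intermediate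
39 | (5R)-4-{[(tert-butyldimethylsilyl)oxy]methyl}-5-[(2Z,6E)-3-{[(tert-butyldiphenylsilyl)oxy]methyl}-9-[(1S,2S)-2-hydroxy-2,6,6-trimethylcyclohexyl]-7-methylnona-2,6-dien-1-yl]furan-2(5H)-one | C/C(=C\CC/C(=C/C[C@H]1OC(=O)C=C1CO[Si](C)(C)C(C)(C)C)CO[Si](c1ccccc1)(c1ccccc1)C(C)(C)C)CC[C@H]1C(C)(C)CCC[C@]1(C)O | intermediate
40 | (5R)-4-(hydroxymethyl)-5-[(2Z,6E)-3-(hydroxymethyl)-9-[(1S,2S)-2-hydroxy-2,6,6-trimethylcyclohexyl]-7-methylnona-2,6-dien-1-yl]furan-2(5H)-one | C/C(=C\CC/C(=C/C[C@H]1OC(=O)C=C1CO)CO)CC[C@H]1C(C)(C)CCC[C@]1(C)O | target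

**Step count and risks**

Total step count: 24. Longest linear sequence: 15 steps (steps 2–10 and 19–24, counted from 3).

Steps most likely to fail, with fallbacks:

Step 4. The enolate 8 may be protonated by the alcohol solvent before it closes, or the face discrimination by the auxiliary in the radical addition may be poor. The fallback sets out from 7 and comes back at 9, forming the two bonds by polar chemistry in separate operations. TiCl4-mediated Hosomi–Sakurai conjugate addition of (3-methylbut-2-en-1-yl)trimethylsilane to 7 (CH2Cl2, −78 °C) bonds the dimethyl-substituted allyl terminus to the ester-bearing carbon, with face control by the same auxiliary, and should give (1S,2R,5S)-8-phenylmenthyl (2R,3RS)-3-methyl-2-(2-methylbut-3-en-2-yl)-4-oxopentanoate F1. Linear-selective hydroformylation of its vinyl group (Rh(acac)(CO)2, bisphosphite ligand, CO/H2, toluene) gives (1S,2R,5S)-8-phenylmenthyl (2R,3RS)-3-methyl-2-(2-methyl-5-oxopentan-2-yl)-4-oxopentanoate F2. Reversible base-mediated intramolecular aldol addition (K2CO3, MeOH, 0 °C), in which only the aldehyde is a competent acceptor and the same A(1,3) argument fixes C2, returns 9.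

Step 6. The acetyl group may migrate from C2 to C3 in the intermediate radical, or the thioacylation of the hindered carbinol in step 5 may be too slow to feed this step. The fallback sets out from 9 and comes back at 11 without a radical. Dehydration of the C3 alcohol toward C4 (the only β-hydrogens) with Martin sulfurane (CH2Cl2, rt) gives (1S,2R,5S)-8-phenylmenthyl (1S,2S)-2-acetyl-2,6,6-trimethylcyclohex-3-ene-1-carboxylate F3, and hydrogenation (H2, Pd/C, EtOAc) gives 11.

Step 10. The β-hydroxy aldehyde may open by retro-aldol cleavage on contact with the Lewis-acidic titanium reagent, or the neopentyl formyl group may be methylenated incompletely. The fallback sets out from 14 and comes back at 15 with a protecting group. Silylation (TESOTf, 2,6-lutidine, CH2Cl2, −78 °C) gives (1S,2S)-2,6,6-trimethyl-2-[(triethylsilyl)oxy]cyclohexane-1-carbaldehyde F4. Wittig methylenation (Ph3PCH3Br, KHMDS, THF, 0 °C), now free of any β-alkoxide, gives triethyl{[(1S,2S)-2-ethenyl-1,3,3-trimethylcyclohexyl]oxy}silane F5, and Bu4NF (THF, rt) gives 15.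

Further compounds
F1 | step 4 | (1S,2R,5S)-8-phenylmenthyl (2R,3RS)-3-methyl-2-(2-methylbut-3-en-2-yl)-4-oxopentanoate | CC(C)(c1ccccc1)[C@H]1CC[C@H](C)C[C@@H]1OC(=O)[C@@H](C(C)(C)C=C)C(C)C(C)=O
F2 | step 4 | (1S,2R,5S)-8-phenylmenthyl (2R,3RS)-3-methyl-2-(2-methyl-5-oxopentan-2-yl)-4-oxopentanoate | CC(C)(c1ccccc1)[C@H]1CC[C@H](C)C[C@@H]1OC(=O)[C@@H](C(C)(C)CCC=O)C(C)C(C)=O
F3 | step 6 | (1S,2R,5S)-8-phenylmenthyl (1S,2S)-2-acetyl-2,6,6-trimethylcyclohex-3-ene-1-carboxylate | CC(C)(c1ccccc1)[C@H]1CC[C@H](C)C[C@@H]1OC(=O)[C@H]1C(C)(C)CC=C[C@]1(C)C(C)=O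
F4 | step 10 | (1S,2S)-2,6,6-trimethyl-2-[(triethylsilyl)oxy]cyclohexane-1-carbaldehyde | O=C[C@H]1C(C)(C)CCC[C@]1(C)O[Si](CC)(CC)CC
F5 | step 10 | triethyl{[(1S,2S)-2-ethenyl-1,3,3-trimethylcyclohexyl]oxy}silane | C=C[C@H]1C(C)(C)CCC[C@]1(C)O[Si](CC)(CC)CC
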